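Numbering: chroman O1, C2 (Me), C3, C4 (isobutyl), C4a, C5–C8, C8a. Ten-membered ring: C2, C3, C9, C10, C11 (Me), C12–C16. C17 is the CMe2OH carbon on C14.
Retrosynthetic cuts, in order: the two aryl–CHO bonds (C6, C8); C10–C11 of the ten-membered ring; O1–C2 of the pyran; the arene bonds C8a–C4a, C5–C6 and C8–C8a; the C4–C4a link (ynolate homologation); C3–C4; C2–C16.
Enabling feature: the benzene ring carries oxygen on C5, C7 and C8a and is joined to the terpene by one C–C bond only (C4a–C4). A siloxyalkyne on C4 and a 3-oxygenated cyclobutenone build this pattern and leave only the C8a oxygen free.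
Forward: terpineol is cut down to a C12–C16 bromide and added across pent-4-en-2-yn-1-ol (C2–C16). The dienol is esterified, rearranged (C3–C4) and homologated to the siloxyalkyne. The rings then form in the order benzene, pyran, ten-membered carbocycle, and the formyl groups come last.
Stereochemistry: C14 comes from (R)-α-terpineol. C3 and C4 come from a chair boron Ireland–Claisen rearrangement (relative: E alkene plus enolate geometry; absolute: chiral diazaborolidine). C2 is set in the pyran closure under control by C3/C4. The Z C11=C12 alkene comes from a Z-selective iodoethylidene Wittig reaction and a stereoretentive Suzuki coupling.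

Key step: step 14

Assumption: the (S,S)-diazaborolidine of step 10 is taken to give the (3S,4S) acid by analogy with simple (E)-allylic alkanoates; the sense is to be confirmed on 18, and the antipodal diamine is equally available.

Step 1
Reactants: 1 (R)-α-terpineol
Product: 2 (R)-α-terpineol tert-butyldimethylsilyl (TBS) ether
Conditions: TBSOTf, 2,6-lutidine, CH2Cl2, 0 °C to rt
Reagents that add atoms: tert-butyldimethylsilyl triflate, CC(C)(C)[Si](C)(C)OS(=O)(=O)C(F)(F)F
Why: Silylation with a silyl triflate caps the hindered tertiary alcohol so that it cannot form a lactol with the C12 aldehyde made next, and the C14 stereocentre bought with 1 is not involved.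

Step 2
Reactants: 2 (R)-α-terpineol TBS ether
Product: 3 (3R)-3-[2-(TBS-oxy)propan-2-yl]-6-oxoheptanal
Conditions: O3, CH2Cl2, −78 °C; then Me2S, −78 °C to rt
Reagents that add atoms: ozone, [O-][O+]=O
Why: Ozonolysis with reductive work-up cleaves the single alkene into the C12 aldehyde and a methyl ketone on C16 without touching C14.

Step 3
Reactants: 3 keto aldehyde
Product: 4 (5R)-5-(2-hydroxyethyl)-6-methyl-6-(TBS-oxy)heptan-2-one
Conditions: NaBH4 (0.3 equiv), CH2Cl2/EtOH 7:3, −78 °C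
Reagents that add atoms: none
Why: Chemoselective borohydride reduction works because an aldehyde is reduced much faster than a methyl ketone at −78 °C with a deficit of hydride.

Step 4
Reactants: 4 keto alcohol
Product: 5 (5R)-6-methyl-6-(TBS-oxy)-5-[2-(TBS-oxy)ethyl]heptan-2-one
Conditions: TBSCl, imidazole, DMF, rt
Reagents that add atoms: tert-butyldimethylsilyl chloride, CC(C)(C)[Si](C)(C)Cl
Why: Imidazole-mediated silylation masks the C12 alcohol with a group that resists Grignard, lithium amide and bromoborane reagents yet leaves under mild acid well before the tertiary TBS ether does.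

Step 5
Reactants: 5 keto bis-silyl ether
Product: 6 (3R)-5-(TBS-oxy)-3-[2-(TBS-oxy)propan-2-yl]pentyl acetate
Conditions: (CF3CO)2O, urea–H2O2, Na2HPO4, CH2Cl2, 0 °C
Reagents that add atoms: urea–hydrogen peroxide (oxygen source, through CF3CO3H), OO.NC(N)=O
Why: Baeyer–Villiger oxidation with buffered trifluoroperacetic acid inserts oxygen on the side of the better migrating primary alkyl group (C16) and so trims off the two carbons that the target does not need.

Step 6
Reactants: 6 acetate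
Product: 7 (3R)-5-(TBS-oxy)-3-[2-(TBS-oxy)propan-2-yl]pentan-1-ol
Conditions: K2CO3 (20 mol %), MeOH, rt
Reagents that add atoms: none
Why: Carbonate-catalysed transesterification removes the acetate and leaves both silyl ethers in place.

Step 7
Reactants: 7 C16 alcohol
Product: 8 (3S)-1-bromo-5-(TBS-oxy)-3-[2-(TBS-oxy)propan-2-yl]pentane (same spatial arrangement at C14; the descriptor changes by priority only)
Conditions: CBr4, PPh3, CH2Cl2, 0 °C
Reagents that add atoms: carbon tetrabromide, BrC(Br)(Br)Br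
Why: The Appel reaction converts the unhindered primary alcohol into the bromide under neutral conditions that silyl ethers tolerate.

Step 8
Reactants: 8 C16 bromide; 9 pent-4-en-2-yn-1-ol
Product: 13 (2E)-2-{(3R)-5-(TBS-oxy)-3-[2-(TBS-oxy)propan-2-yl]pentyl}penta-2,4-dien-1-ol, via chloromagnesium alkoxide 10 (not isolated), via Grignard reagent 11 (not isolated), via magnesium chelate 12 (not isolated)
Conditions: 8, Mg, THF, 35 °C; 9 (1.5 equiv), i-PrMgCl, THF, −20 °C; combine, CuI (10 mol %), −20 °C to rt; aq NH4Cl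
Reagents that add atoms: none
Why: In this copper-catalysed anti-carbomagnesiation of a propargylic alkoxide the alkyl group adds to the carbon next to CH2O (bond C2–C16) and magnesium ends on C3 inside a five-membered chelate, so protonation gives the E alkene with the vinyl group trans to CH2OH.

Step 9
Reactants: 13 dienol; 14 4-methylpentanoic acid
Product: 15 4-methylpentanoate ester of 13
Conditions: DCC, DMAP (10 mol %), CH2Cl2, 0 °C to rt
Reagents that add atoms: none
Why: Steglich esterification joins the allylic alcohol and the acid without strong acid or heat, so the E diene is preserved.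

Step 10
Reactants: 15 allylic ester
Product: 18 (2S,3S,7R)-9-(TBS-oxy)-3-ethenyl-4-methylidene-2-(2-methylpropyl)-7-[2-(TBS-oxy)propan-2-yl]nonanoic acid (3S,4S,14R in target numbering), via boron ketene acetal 16 (not isolated), via boron carboxylate 17 (not isolated)
Conditions: (S,S)-N,N'-bis[3,5-bis(trifluoromethyl)benzenesulfonyl]-1,2-diphenylethane-1,2-diamine, BBr3, CH2Cl2, rt, then vacuum; 15, i-Pr2NEt, CH2Cl2, −78 °C; then −20 to 4 °C; aq work-up
Reagents that add atoms: none
Why: In this enantioselective boron Ireland–Claisen rearrangement i-Pr2NEt in CH2Cl2 gives the ketene acetal with the isobutyl group cis to O–B, the chair transition state with the E alkene turns that geometry into the syn C3/C4 pair while forming C3–C4 and the C2 methylidene, and the chiral diazaborolidine selects the enolate face and so the absolute configuration, which the remote C14 cannot influence.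

Step 11
Reactants: 18 acid
Product: 19 methyl ester of 18
Conditions: MeI, K2CO3, DMF, rt
Reagents that add atoms: iodomethane, CI
Why: Carboxylate alkylation gives the methyl ester needed for the homologation without forming an enolate, so C4 is not epimerised.

Step 12
Reactants: 19 methyl ester
Product: 22 triisopropylsilyl (TIPS) ynol ether TIPSO–C5≡C4a–C4H(i-Bu)–C3H(vinyl)–C2(=CH2)–C16 chain (3S,4S,14R), via dibromo enolate 20 (not isolated), via lithium ynolate 21 (not isolated)
Conditions: TMPH, n-BuLi, THF, 0 °C; CH2Br2, −78 °C; 19, −78 °C; n-BuLi (slight excess), −78 °C to rt; TIPSCl, −78 to 0 °C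
Reagents that add atoms: dibromomethane, BrCBr; triisopropylsilyl chloride, CC(C)[Si](Cl)(C(C)C)C(C)C
Why: In the Kowalski ynolate synthesis acylation of dibromomethyllithium, deprotonation and bromine–lithium exchange trigger a 1,2-shift of C4 with retention onto the new carbon C4a (the old ester carbon becomes C5), the bulky TIPSCl silylates the ynolate on oxygen, and n-BuLi is held to a small excess because C3–H is doubly allylic.

Step 13
Reactants: 23 cyclobutane-1,3-dione
Product: 24 3-(triisopropylsilyloxy)cyclobut-2-en-1-one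
Conditions: TIPSCl, Et3N, CH2Cl2, 0 °C
Reagents that add atoms: triisopropylsilyl chloride, CC(C)[Si](Cl)(C(C)C)C(C)C
Why: O-Silylation of the strongly acidic enol form of 23 gives the vinylogous silyl ester, chosen over an alkyl ether because fluoride can free O7 at the end, whereas Lewis acid dealkylation beside a formyl group would first break the tertiary O1–C2 bond.

Step 14
Reactants: 22 siloxyalkyne; 24 3-(triisopropylsilyloxy)cyclobut-2-en-1-one
Product: 29 2-alkyl-3,5-bis(TIPS-oxy)phenol with free OH on C8a and TIPS ethers on C5 and C7 (3S,4S,14R), via vinylketene 25 (not isolated), via vinylcyclobutenone 26 (not isolated), via dienylketene 27 (not isolated), via cyclohexadienone 28 (not isolated)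
Conditions: 22, 24 (1.5 equiv), toluene, 80 then 110 °C, sealed tube, argon
Reagents that add atoms: none
Why: On heating, 24 undergoes conrotatory ring opening to vinylketene 25; the alkyne carbon remote from oxygen (C4a) adds to the ketene carbonyl carbon (future C8a) and C5 joins C6, so cyclobutenone 26 forms as a single regioisomer. Compound 26 reopens to dienylketene 27, which closes the benzene ring, the only ring made here, by a disrotatory six-electron electrocyclisation (C8 to C8a), and enolisation of dienone 28 delivers 29. The closest known reaction type is the Danheiser benzannulation of a cyclobutenone with a Kowalski-type siloxyalkyne, applied here to an oxygen-substituted cyclobutenone and a branched alkyne. No lasting stereocentre is formed (C6 of 26 is lost on aromatisation), and the neutral medium leaves C3, C4 and C14 alone. The step needs regioselectivity, secured by the polar match between the ketene carbonyl carbon and the alkyne carbon beta to oxygen, and chemoselectivity, secured because the ketene reacts with the electron-rich alkyne far faster than with the two unactivated alkenes. Only the C8a oxygen emerges unprotected, so only O1 can close the pyran.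

Step 15
Reactants: 29 phenol
Product: 31 (2R,3S,4S,14R)-chroman with C2 methyl, C3 vinyl, C4 isobutyl, 5,7-bis(TIPS-oxy), C17 TBS ether and free C12 alcohol, via silyl ether chroman 30 (not isolated)
Conditions: TsOH·H2O (20 mol %), CH2Cl2, 0 °C to rt; then MeOH, rt
Reagents that add atoms: none
Why: In this Brønsted acid-catalysed Markovnikov hydroalkoxylation (the closure used for cannabinoid pyrans) the more basic 1,1-disubstituted alkene is protonated and only the free C8a phenol reaches C2 in a 6-exo mode; C2 is set under substrate control, allylic 1,2-strain holding C3–H beside C16 so that O1 adds to the face that leaves C16 trans to the vinyl group, the bias is expected to be modest and the C2 epimers are separated at 31, and methanol then removes only the primary silyl ether.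

Step 16
Reactants: 31 chroman alcohol
Product: 32 chroman C12 aldehyde
Conditions: Dess–Martin periodinane, CH2Cl2, 0 °C to rt
Reagents that add atoms: none
Why: Dess–Martin oxidation stops at the aldehyde under near-neutral conditions and spares the silyl ethers, the vinyl group and the electron-rich arene.

Step 17
Reactants: 32 aldehyde
Product: 33 (Z)-C11 iodoalkene (C12H=C11(I)CH3 with iodine cis to C13)
Conditions: EtPPh3I, n-BuLi, THF, rt; I2, −78 °C; NaHMDS, −20 °C; 32, −78 °C
Reagents that add atoms: ethyltriphenylphosphonium iodide, CC[P+](c1ccccc1)(c1ccccc1)c1ccccc1.[I-]; iodine, II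
Why: The Stork–Zhao-type Wittig olefination with the alpha-iodoethylidene ylide is Z-selective for unbranched aldehydes and places iodine cis to C13, as the ring alkene requires.

Step 18
Reactants: 33 iodoalkene
Product: 35 silyl-protected tricycle with the ten-membered ring closed and the Z C11=C12 alkene, via alkylborane 34 (not isolated)
Conditions: 9-BBN, THF, rt; then slow addition to Pd(dppf)Cl2 (20 mol %), AsPh3, Cs2CO3, DMF/THF/H2O, 45 °C, about 1 mM
Reagents that add atoms: none
Why: 9-BBN adds only to the monosubstituted C9=C10 alkene, and the intramolecular B-alkyl Suzuki–Miyaura coupling under high dilution forms C10–C11 with retention of the iodoalkene geometry, which gives the Z ring alkene.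

Step 19
Reactants: 35 protected tricycle
Product: 36 5,7-dihydroxychroman tricycle with free C17 alcohol
Conditions: TBAF, THF, rt to 50 °C, argon
Reagents that add atoms: none
Why: Fluoride-mediated desilylation removes the two aryl TIPS ethers at once and the tertiary TBS ether on warming, under basic conditions that do not harm the tertiary aryl ether or the Z alkene.

Step 20
Reactants: 36 triol
Product: 37 CNP0570248.1 (2R,3S,4S,14R; Z alkene)
Conditions: MgCl2, Et3N, (CH2O)n, MeCN, reflux; then 1 M HCl, 0 °C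
Reagents that add atoms: paraformaldehyde (as formaldehyde), C=O
Why: In the Casnati–Skattebøl ortho-formylation each magnesium phenoxide (O5, O7) delivers formaldehyde to a free ortho carbon and a second formaldehyde takes up hydride, so C6 and C8, the only open ring positions, are both formylated under basic conditions that spare the tertiary alcohol, the tertiary aryl ether and the alkene.

Compound list
1 | (R)-α-terpineol | CC1=CC[C@@H](CC1)C(C)(C)O | starting material
2 | (R)-α-terpineol TBS ether | CC1=CC[C@@H](CC1)C(C)(C)O[Si](C)(C)C(C)(C)C | intermediate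
3 | (3R)-3-[2-(TBS-oxy)propan-2-yl]-6-oxoheptanal | CC(=O)CC[C@@H](C(C)(C)O[Si](C)(C)C(C)(C)C)CC=O | intermediate
4 | (5R)-5-(2-hydroxyethyl)-6-methyl-6-(TBS-oxy)heptan-2-one | CC(=O)CC[C@@H](C(C)(C)O[Si](C)(C)C(C)(C)C)CCO | intermediate
5 | (5R)-6-methyl-6-(TBS-oxy)-5-[2-(TBS-oxy)ethyl]heptan-2-one | CC(=O)CC[C@@H](C(C)(C)O[Si](C)(C)C(C)(C)C)CCO[Si](C)(C)C(C)(C)C | intermediate
6 | (3R)-5-(TBS-oxy)-3-[2-(TBS-oxy)propan-2-yl]pentyl acetate | CC(=O)OCC[C@@H](C(C)(C)O[Si](C)(C)C(C)(C)C)CCO[Si](C)(C)C(C)(C)C | intermediate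
7 | (3R)-5-(TBS-oxy)-3-[2-(TBS-oxy)propan-2-yl]pentan-1-ol | OCC[C@@H](C(C)(C)O[Si](C)(C)C(C)(C)C)CCO[Si](C)(C)C(C)(C)C | intermediate
8 | (3S)-1-bromo-5-(TBS-oxy)-3-[2-(TBS-oxy)propan-2-yl]pentane | BrCC[C@@H](C(C)(C)O[Si](C)(C)C(C)(C)C)CCO[Si](C)(C)C(C)(C)C | intermediate
9 | pent-4-en-2-yn-1-ol | C=CC#CCO | starting material
10 | chloromagnesium alkoxide of 9 | C=CC#CCO[Mg]Cl | intermediate
11 | Grignard reagent of 8 | Br[Mg]CC[C@@H](C(C)(C)O[Si](C)(C)C(C)(C)C)CCO[Si](C)(C)C(C)(C)C | intermediate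
12 | cyclic alkenylmagnesium alkoxide (Mg bound to C3 and to the CH2O oxygen) | C=CC1=C(CC[C@@H](C(C)(C)O[Si](C)(C)C(C)(C)C)CCO[Si](C)(C)C(C)(C)C)CO[Mg]1 | intermediate
13 | (2E)-2-{(3R)-5-(TBS-oxy)-3-[2-(TBS-oxy)propan-2-yl]pentyl}penta-2,4-dien-1-ol | OC/C(CC[C@@H](C(C)(C)O[Si](C)(C)C(C)(C)C)CCO[Si](C)(C)C(C)(C)C)=C/C=C | intermediate
14 | 4-methylpentanoic acid | CC(C)CCC(=O)O | starting material
15 | 4-methylpentanoate ester of 13 | CC(C)CCC(=O)OC/C(CC[C@@H](C(C)(C)O[Si](C)(C)C(C)(C)C)CCO[Si](C)(C)C(C)(C)C)=C/C=C | intermediate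
16 | boron ketene acetal of 15 (isobutyl cis to O–B, (S,S)-diazaborolidine on oxygen) | CC(C)C/C=C(\OB1N(S(=O)(=O)c2cc(cc(c2)C(F)(F)F)C(F)(F)F)[C@@H](c2ccccc2)[C@H](c2ccccc2)N1S(=O)(=O)c1cc(cc(c1)C(F)(F)F)C(F)(F)F)OC/C(CC[C@@H](C(C)(C)O[Si](C)(C)C(C)(C)C)CCO[Si](C)(C)C(C)(C)C)=C/C=C | intermediate
17 | boron carboxylate of 18 | O=C(OB1N(S(=O)(=O)c2cc(cc(c2)C(F)(F)F)C(F)(F)F)[C@@H](c2ccccc2)[C@H](c2ccccc2)N1S(=O)(=O)c1cc(cc(c1)C(F)(F)F)C(F)(F)F)[C@@H](CC(C)C)[C@H](C=C)C(=C)CC[C@@H](C(C)(C)O[Si](C)(C)C(C)(C)C)CCO[Si](C)(C)C(C)(C)C | intermediate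
18 | (2S,3S,7R)-9-(TBS-oxy)-3-ethenyl-4-methylidene-2-(2-methylpropyl)-7-[2-(TBS-oxy)propan-2-yl]nonanoic acid | OC(=O)[C@@H](CC(C)C)[C@H](C=C)C(=C)CC[C@@H](C(C)(C)O[Si](C)(C)C(C)(C)C)CCO[Si](C)(C)C(C)(C)C | intermediate
19 | methyl ester of 18 | COC(=O)[C@@H](CC(C)C)[C@H](C=C)C(=C)CC[C@@H](C(C)(C)O[Si](C)(C)C(C)(C)C)CCO[Si](C)(C)C(C)(C)C | intermediate
20 | lithium enolate of the dibromomethyl ketone from 19 | [Li]OC(=C(Br)Br)[C@@H](CC(C)C)[C@H](C=C)C(=C)CC[C@@H](C(C)(C)O[Si](C)(C)C(C)(C)C)CCO[Si](C)(C)C(C)(C)C | intermediate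
21 | lithium ynolate LiO–C5≡C4a–C4 | [Li]OC#C[C@@H](CC(C)C)[C@H](C=C)C(=C)CC[C@@H](C(C)(C)O[Si](C)(C)C(C)(C)C)CCO[Si](C)(C)C(C)(C)C | intermediate
22 | TIPS ynol ether (siloxyalkyne, 3S,4S,14R) | CC(C)[Si](C(C)C)(C(C)C)OC#C[C@@H](CC(C)C)[C@H](C=C)C(=C)CC[C@@H](C(C)(C)O[Si](C)(C)C(C)(C)C)CCO[Si](C)(C)C(C)(C)C | intermediate
23 | cyclobutane-1,3-dione | O=C1CC(=O)C1 | starting material
24 | 3-(triisopropylsilyloxy)cyclobut-2-en-1-one | O=C1C=C(O[Si](C(C)C)(C(C)C)C(C)C)C1 | intermediate
25 | 3-(triisopropylsilyloxy)buta-1,3-dien-1-one (vinylketene) | O=C=CC(=C)O[Si](C(C)C)(C(C)C)C(C)C | intermediate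
26 | (2+2) adduct: 2-alkyl-3-(TIPS-oxy)-4-[1-(TIPS-oxy)ethenyl]cyclobut-2-en-1-one (C6 unassigned) | O=C1C([C@@H](CC(C)C)[C@H](C=C)C(=C)CC[C@@H](C(C)(C)O[Si](C)(C)C(C)(C)C)CCO[Si](C)(C)C(C)(C)C)=C(O[Si](C(C)C)(C(C)C)C(C)C)C1C(=C)O[Si](C(C)C)(C(C)C)C(C)C | intermediate
27 | dienylketene O=C8a=C4a–C5=C6–C7=C8 | O=C=C([C@@H](CC(C)C)[C@H](C=C)C(=C)CC[C@@H](C(C)(C)O[Si](C)(C)C(C)(C)C)CCO[Si](C)(C)C(C)(C)C)C(O[Si](C(C)C)(C(C)C)C(C)C)=CC(=C)O[Si](C(C)C)(C(C)C)C(C)C | intermediate
28 | 2-alkyl-3,5-bis(TIPS-oxy)cyclohexa-2,4-dien-1-one | O=C1CC(O[Si](C(C)C)(C(C)C)C(C)C)=CC(O[Si](C(C)C)(C(C)C)C(C)C)=C1[C@@H](CC(C)C)[C@H](C=C)C(=C)CC[C@@H](C(C)(C)O[Si](C)(C)C(C)(C)C)CCO[Si](C)(C)C(C)(C)C | intermediate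
29 | 2-alkyl-3,5-bis(TIPS-oxy)phenol (free OH on C8a; 3S,4S,14R) | Oc1cc(O[Si](C(C)C)(C(C)C)C(C)C)cc(O[Si](C(C)C)(C(C)C)C(C)C)c1[C@@H](CC(C)C)[C@H](C=C)C(=C)CC[C@@H](C(C)(C)O[Si](C)(C)C(C)(C)C)CCO[Si](C)(C)C(C)(C)C | intermediate
30 | (2R,3S,4S,14R)-chroman, C12 and C17 TBS ethers | CC(C)(C)[Si](C)(C)OCC[C@H](C(C)(C)O[Si](C)(C)C(C)(C)C)CC[C@@]1(C)Oc2cc(O[Si](C(C)C)(C(C)C)C(C)C)cc(O[Si](C(C)C)(C(C)C)C(C)C)c2[C@@H](CC(C)C)[C@@H]1C=C | intermediate
31 | (2R,3S,4S,14R)-chroman, free C12 alcohol | OCC[C@H](C(C)(C)O[Si](C)(C)C(C)(C)C)CC[C@@]1(C)Oc2cc(O[Si](C(C)C)(C(C)C)C(C)C)cc(O[Si](C(C)C)(C(C)C)C(C)C)c2[C@@H](CC(C)C)[C@@H]1C=C | intermediate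
32 | chroman C12 aldehyde | O=CC[C@H](C(C)(C)O[Si](C)(C)C(C)(C)C)CC[C@@]1(C)Oc2cc(O[Si](C(C)C)(C(C)C)C(C)C)cc(O[Si](C(C)C)(C(C)C)C(C)C)c2[C@@H](CC(C)C)[C@@H]1C=C | intermediate
33 | chroman (Z)-C11 iodoalkene | C/C(I)=C/C[C@H](C(C)(C)O[Si](C)(C)C(C)(C)C)CC[C@@]1(C)Oc2cc(O[Si](C(C)C)(C(C)C)C(C)C)cc(O[Si](C(C)C)(C(C)C)C(C)C)c2[C@@H](CC(C)C)[C@@H]1C=C | intermediate
34 | C10 B-alkyl-9-borabicyclo[3.3.1]nonane of 33 | C/C(I)=C/C[C@H](C(C)(C)O[Si](C)(C)C(C)(C)C)CC[C@@]1(C)Oc2cc(O[Si](C(C)C)(C(C)C)C(C)C)cc(O[Si](C(C)C)(C(C)C)C(C)C)c2[C@@H](CC(C)C)[C@@H]1CCB1C2CCCC1CCC2 | intermediate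
35 | silyl-protected tricycle (Z alkene) | C/C1=C/C[C@H](C(C)(C)O[Si](C)(C)C(C)(C)C)CC[C@@]2(C)Oc3cc(O[Si](C(C)C)(C(C)C)C(C)C)cc(O[Si](C(C)C)(C(C)C)C(C)C)c3[C@@H](CC(C)C)[C@@H]2CC1 | intermediate
36 | deformyl triol | C/C1=C/C[C@H](C(C)(C)O)CC[C@@]2(C)Oc3cc(O)cc(O)c3[C@@H](CC(C)C)[C@@H]2CC1 | intermediate
37 | CNP0570248.1 | C/C1=C/C[C@H](C(C)(C)O)CC[C@@]2(C)Oc3c(C=O)c(O)c(C=O)c(O)c3[C@@H](CC(C)C)[C@@H]2CC1 | target

Total steps: 20. Longest linear sequence: 19 (steps 1–12 and 14–20).

Step 15 is the weakest point. The closure may show poor facial selectivity at C2, the C2 cation may take up hydride from the doubly activated C3–H, and the tertiary silyl ether may ionise. The fallback replaces the free cation by a stereospecific substitution. It sets out from 29 and returns at 30.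
- Acetylation (Ac2O, pyridine) gives the aryl acetate F1.
- m-CPBA at 0 °C epoxidises the 1,1-disubstituted alkene in preference to the vinyl group, from the face turned away from the bulky C4 substituent. This gives the 2,2-disubstituted epoxide F2, which is freed from its C2 epimer at this stage.
- Mild methanolysis of the acetate gives the epoxy phenol F3.
- Catalytic camphorsulfonic acid opens F3 in the 6-exo mode at the tertiary carbon with inversion and gives the 2-(hydroxymethyl)chroman F4.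
- I2, PPh3 and imidazole give the iodomethyl chroman F5, and Bu3SnH with AIBN removes iodine to give 30.

Step 18 comes next. Closing a ten-membered ring by cross-coupling may lose out to oligomerisation, protodeboronation or reduction of the carbon–iodine bond. The fallback moves the ring closure from C10–C11 to the C11=C12 double bond. It sets out from 30 (isolated by leaving out the methanol stage of step 15) and returns at 35.
- 9-BBN gives the alkylborane F6.
- Intermolecular Suzuki coupling with 2-bromopropene (Pd(dppf)Cl2, K3PO4) gives the isopropenyl-terminated chroman F7.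
- TsOH in MeOH frees the primary alcohol F8, and Dess–Martin oxidation gives the aldehyde F9.
- Methylenation with Ph3P=CH2 gives the diene F10.
- Ring-closing metathesis with the second-generation Hoveyda–Grubbs catalyst in dilute toluene closes the trisubstituted alkene and gives 35. In a ten-membered ring the Z isomer is the less strained one.

Step 14 is third. The vinylogous silyl ester may resist ring opening at temperatures that the siloxyalkyne tolerates, silyl transfer may consume it, and surplus ketene may acylate the new phenol. The fallback keeps the same bonds and the same ketene 25 but generates it with light. It sets out from 22 and returns at 29.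
- Butane-2,3-dione with TIPSOTf and Et3N gives the enol silyl ether F11.
- LiHMDS and 2,2,2-trifluoroethyl trifluoroacetate give the trifluoroacetyl ketone F12.
- Diazo transfer with MsN3 and Et3N gives the diazo ketone F13.
- Irradiation of F13 with 22 in CH2Cl2 releases 25 by photochemical Wolff rearrangement at room temperature, and brief heating carries 26 to 28 through to 29.

Further compounds
F1 | step 15 | aryl acetate of 29 | CC(=O)Oc1cc(O[Si](C(C)C)(C(C)C)C(C)C)cc(O[Si](C(C)C)(C(C)C)C(C)C)c1[C@@H](CC(C)C)[C@H](C=C)C(=C)CC[C@@H](C(C)(C)O[Si](C)(C)C(C)(C)C)CCO[Si](C)(C)C(C)(C)C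
F2 | step 15 | C2 epoxide of F1 | CC(=O)Oc1cc(O[Si](C(C)C)(C(C)C)C(C)C)cc(O[Si](C(C)C)(C(C)C)C(C)C)c1[C@@H](CC(C)C)[C@H](C=C)[C@]2(CO2)CC[C@@H](C(C)(C)O[Si](C)(C)C(C)(C)C)CCO[Si](C)(C)C(C)(C)C
F3 | step 15 | epoxy phenol | Oc1cc(O[Si](C(C)C)(C(C)C)C(C)C)cc(O[Si](C(C)C)(C(C)C)C(C)C)c1[C@@H](CC(C)C)[C@H](C=C)[C@]2(CO2)CC[C@@H](C(C)(C)O[Si](C)(C)C(C)(C)C)CCO[Si](C)(C)C(C)(C)C
F4 | step 15 | 2-(hydroxymethyl)chroman | CC(C)(C)[Si](C)(C)OCC[C@H](C(C)(C)O[Si](C)(C)C(C)(C)C)CC[C@@]1(CO)Oc2cc(O[Si](C(C)C)(C(C)C)C(C)C)cc(O[Si](C(C)C)(C(C)C)C(C)C)c2[C@@H](CC(C)C)[C@@H]1C=C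
F5 | step 15 | 2-(iodomethyl)chroman | CC(C)(C)[Si](C)(C)OCC[C@H](C(C)(C)O[Si](C)(C)C(C)(C)C)CC[C@@]1(CI)Oc2cc(O[Si](C(C)C)(C(C)C)C(C)C)cc(O[Si](C(C)C)(C(C)C)C(C)C)c2[C@@H](CC(C)C)[C@@H]1C=C
F6 | step 18 | C10 B-alkyl-9-borabicyclo[3.3.1]nonane of 30 | CC(C)(C)[Si](C)(C)OCC[C@H](C(C)(C)O[Si](C)(C)C(C)(C)C)CC[C@@]1(C)Oc2cc(O[Si](C(C)C)(C(C)C)C(C)C)cc(O[Si](C(C)C)(C(C)C)C(C)C)c2[C@@H](CC(C)C)[C@@H]1CCB1C2CCCC1CCC2
F7 | step 18 | chroman with C10–C11(Me)=CH2 side chain, C12 TBS ether | CC(C)(C)[Si](C)(C)OCC[C@H](C(C)(C)O[Si](C)(C)C(C)(C)C)CC[C@@]1(C)Oc2cc(O[Si](C(C)C)(C(C)C)C(C)C)cc(O[Si](C(C)C)(C(C)C)C(C)C)c2[C@@H](CC(C)C)[C@@H]1CCC(C)=C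
F8 | step 18 | C12 alcohol of F7 | OCC[C@H](C(C)(C)O[Si](C)(C)C(C)(C)C)CC[C@@]1(C)Oc2cc(O[Si](C(C)C)(C(C)C)C(C)C)cc(O[Si](C(C)C)(C(C)C)C(C)C)c2[C@@H](CC(C)C)[C@@H]1CCC(C)=C
F9 | step 18 | C12 aldehyde | O=CC[C@H](C(C)(C)O[Si](C)(C)C(C)(C)C)CC[C@@]1(C)Oc2cc(O[Si](C(C)C)(C(C)C)C(C)C)cc(O[Si](C(C)C)(C(C)C)C(C)C)c2[C@@H](CC(C)C)[C@@H]1CCC(C)=C
F10 | step 18 | metathesis diene | C=CC[C@H](C(C)(C)O[Si](C)(C)C(C)(C)C)CC[C@@]1(C)Oc2cc(O[Si](C(C)C)(C(C)C)C(C)C)cc(O[Si](C(C)C)(C(C)C)C(C)C)c2[C@@H](CC(C)C)[C@@H]1CCC(C)=C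
F11 | step 14 | 3-(triisopropylsilyloxy)but-3-en-2-one | CC(=O)C(=C)O[Si](C(C)C)(C(C)C)C(C)C
F12 | step 14 | 1,1,1-trifluoro-5-(triisopropylsilyloxy)hex-5-ene-2,4-dione | O=C(CC(=O)C(=C)O[Si](C(C)C)(C(C)C)C(C)C)C(F)(F)F
F13 | step 14 | 1-diazo-3-(triisopropylsilyloxy)but-3-en-2-one | [N-]=[N+]=CC(=O)C(=C)O[Si](C(C)C)(C(C)C)C(C)C
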